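**Plan**

Numbering: ring C1(C7H2OAc)=C2–C3(OH)–C4–C5–C6(OH), oxirane on C4–C5 (a 7-oxabicyclo[4.1.0]hept-3-ene); side chain C1'–C12' on C4.
Cuts, in retrosynthetic order: C7–OAc back to a C7 ethyl ester; C5'–C6', the σ-bond between the two vinylic CH carbons in the middle of the C2'–C7' triene; C1'–C2'; finally the ring olefin C1=C2 is hidden in a cyclopentadiene adduct, which leads to the symmetric quinone diester 2.
Enabling feature: C5' and C6' are unsubstituted sp2 CH, C4'=C5' is E-disubstituted, and C7' carries a methyl cis to C5', which is the imprint of a syn methylmetalation of a terminal alkyne. C1'–C4' insulate this site from the oxirane ring, so a dienyl iodide on the finished ring, a C8 enyne and AlMe3 can be joined in one flask.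
Forward order: the carbocycle comes from the quinone. The Diels–Alder cage goes on as a temporary ring, then the oxirane and both carbinols are made and the cage is removed. The C1' aldehyde takes up the C2'–C5' iodoenyne, this is turned into the dienyl iodide, methylalumination/cross-coupling completes the chain, the ester becomes CH2OAc, and the TES groups come off.
Stereochemistry: one catalytic asymmetric Diels–Alder reaction fixes the absolute sense. The folded endo cage sends peroxide and hydride to its convex face, which sets C4/C5 and then C3/C6 (hydroxyls cis to each other, trans to the oxirane). C1' comes from Cornforth-controlled addition to the epoxy aldehyde, and the chain olefins come from syn carbo-/hydrometalation and stereoretentive couplings.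

Key step: step 16

Assumption: with the (S,S)-ligand the diene is taken to add to the face of 2 that gives 4 as drawn (the equally available (R,R)-ligand is used should the mirror image form). Cyclopentadiene 3 is cracked from commercial dicyclopentadiene just before use and is counted as a starting material.

**Route** (TES = triethylsilyl)

Step 1
Reactants: 1 diethyl 2,5-dihydroxyterephthalate
Product: 2 diethyl 3,6-dioxocyclohexa-1,4-diene-1,4-dicarboxylate
Conditions: Ag2O, MgSO4, CH2Cl2, rt, dark; filtration through Celite
Reagents that add atoms: none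
Why: Oxidation of a hydroquinone to the p-quinone with Ag2O under neutral anhydrous conditions is the standard entry to ester-bearing quinones, and MgSO4 binds the water that would otherwise add to this electrophilic product.

Step 2
Reactants: 2 quinone diester; 3 cyclopenta-1,3-diene
Product: 4 endo adduct, diethyl 5,8-dioxo-1,4,4a,5,8,8a-hexahydro-1,4-methanonaphthalene-4a,7-dicarboxylate
Conditions: Gd(OTf)3 (10 mol %), (S,S)-Ph-pybox (12 mol %), 4 Å MS, CH2Cl2, −78 °C, slow addition of 3 (1.1 equiv)
Reagents that add atoms: none
Why: Enantioselective Lewis-acid-catalysed quinone Diels–Alder reaction, in which the ester and the neighbouring quinone carbonyl chelate the gadolinium–pybox complex, which activates one of the two homotopic ester-bearing double bonds and shields one of its faces, so that endo addition sets C1, C2 and both bridgeheads at once.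

Step 3
Reactants: 4 endo adduct
Product: 5 convex-face C4–C5 epoxide of 4
Conditions: t-BuOOH (decane solution), DBU (cat.), CH2Cl2, 0 °C
Reagents that add atoms: tert-butyl hydroperoxide, CC(C)(C)OO
Why: Weitz–Scheffer nucleophilic epoxidation, in which the peroxide anion adds to C5 of the triply activated C4=C5 bond from the open convex face (the concave face lies over the norbornene C=C) and the enolate closes the oxirane on that face, while the unactivated norbornene olefin does not react.

Step 4
Reactants: 5 epoxy diketone
Product: 6 diol with C3–OH and C6–OH on the concave face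
Conditions: NaBH4, CeCl3·7H2O, MeOH, −78 to −40 °C
Reagents that add atoms: none
Why: Luche reduction, in which hydride can reach both ketones only from the convex face that already carries the oxirane, so that both hydroxyls end up cis to each other and trans to the oxirane, while low temperature and the cerium salt spare the esters and the oxirane.

Step 5
Reactants: 6 diol
Product: 7 bis-TES ether of 6
Conditions: TESOTf, 2,6-lutidine, CH2Cl2, 0 °C to rt
Reagents that add atoms: triethylsilyl trifluoromethanesulfonate, CC[Si](CC)(CC)OS(=O)(=O)C(F)(F)F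
Why: Silylation of hindered secondary alcohols with a silyl triflate and a non-nucleophilic base is reliable, and TES is chosen because it can be removed at the end under almost neutral conditions.

Step 6
Reactants: 7 bis-TES cage compound
Product: 8 diethyl (1S,2S,5R,6S)-2,5-bis(triethylsilyloxy)-7-oxabicyclo[4.1.0]hept-3-ene-1,4-dicarboxylate
Conditions: Ph2O, 240 °C, N2 stream, base-washed glass
Reagents that add atoms: none
Why: Thermal retro-Diels–Alder reaction, favoured because the released dienophile is an α,β-unsaturated ester, the adduct is strained by its quaternary C1 and by two silyloxy groups pressed against the norbornene olefin, and volatile cyclopentadiene is swept out, so that C1=C2 appears without touching the four ring stereocentres.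

Step 7
Reactants: 8 diester
Product: 9 C1' primary alcohol (CH2OH on oxirane carbon C4, C7 ethyl ester kept)
Conditions: LiBH4, THF, 0 °C
Reagents that add atoms: none
Why: Chemoselective borohydride reduction, in which the glycidic ester on C4 is activated toward a nucleophilic hydride by its α-oxygen whereas the conjugated C7 ester is deactivated, so that only C1' is taken to the alcohol.

Step 8
Reactants: 9 primary alcohol
Product: 10 epoxy aldehyde (CHO on C4)
Conditions: (n-Pr4N)RuO4 (5 mol %), NMO, 4 Å MS, CH2Cl2, rt
Reagents that add atoms: none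
Why: Ley–Griffith oxidation is neutral and stops at the aldehyde, which cannot epimerise because C4 is quaternary.

Step 9
Reactants: 11 1,4-bis(trimethylsilyl)buta-1,3-diyne
Product: 13 buta-1,3-diynyl(trimethyl)silane, via lithium diynide 12 (not isolated)
Conditions: MeLi·LiBr (1.0 equiv), Et2O, 0 °C to rt; then H2O, 0 °C
Reagents that add atoms: none
Why: Selective mono-desilylation, in which one equivalent of MeLi attacks one silicon of the symmetric diyne, the charge of the resulting diynide protects the second silyl group, and water then gives the terminal diyne.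

Step 10
Reactants: 13 silyl diyne
Product: 15 [(3E)-4-iodo-3-methylbut-3-en-1-yn-1-yl]trimethylsilane, via alkenylalane 14 (not isolated)
Conditions: AlMe3, Cp2ZrCl2 (cat.), CH2Cl2, rt; then I2, THF, −30 to 0 °C
Reagents that add atoms: trimethylaluminium, C[Al](C)C; iodine, [I][I]
Why: Negishi carboalumination adds CH3 and aluminium syn across the terminal, unsilylated triple bond with aluminium on the terminus, and iodinolysis with retention gives the E-iodide.

Step 11
Reactants: 15 silyl iodoenyne
Product: 16 (1E)-1-iodo-2-methylbut-1-en-3-yne
Conditions: K2CO3 (cat.), MeOH, 0 °C to rt; kept as an Et2O solution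
Reagents that add atoms: none
Why: Carbonate-catalysed methanolysis of an alkynyl–silicon bond is fast and leaves the vinylic iodide untouched.

Step 12
Reactants: 10 epoxy aldehyde; 16 iodoenyne
Product: 18 (1'S)-enynyl carbinol, via alkenylchromium dichloride 17 (not isolated)
Conditions: CrCl2 (excess), NiCl2 (1 mol %), DMSO, rt
Reagents that add atoms: none
Why: Nozaki–Hiyama–Kishi reaction, in which zerovalent nickel inserts into the C–I bond, the alkenyl group passes with retention to trivalent chromium, and this non-basic, non-chelating nucleophile adds only to the aldehyde, attacking the Cornforth conformer (C=O antiperiplanar to the C4–O bond) on the side away from C5 to give the anti epoxy alcohol, (S) at C1'.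

Step 13
Reactants: 18 carbinol
Product: 19 tris-TES enyne
Conditions: TESOTf, 2,6-lutidine, CH2Cl2, −78 to 0 °C
Reagents that add atoms: triethylsilyl trifluoromethanesulfonate, CC[Si](CC)(CC)OS(=O)(=O)C(F)(F)F
Why: Silyl triflate silylation covers the hindered C1' hydroxyl, which would otherwise form an aluminium alkoxide next to the oxirane in step 16 and compete in step 18.

Step 14
Reactants: 19 tris-TES enyne
Product: 21 (2'E,4'E)-dienyl iodide, via alkenylzirconocene chloride 20 (not isolated)
Conditions: Cp2Zr(H)Cl, THF, rt, dark; then I2, THF, −78 to 0 °C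
Reagents that add atoms: iodine, [I][I]
Why: Hydrozirconation of the terminal alkyne is a syn addition that places zirconium on C5' and is much faster than attack on the hindered ester or oxirane, and iodinolysis with retention gives the E-iodide.

Step 15
Reactants: 22 5-bromo-2-methylpent-2-ene
Product: 23 6-methylhept-5-en-1-yne
Conditions: LiC≡CH·H2NCH2CH2NH2, DMSO, 10 °C to rt
Reagents that add atoms: lithium acetylide–ethylenediamine complex, [Li]C#C.NCCN
Why: SN2 alkylation of lithium acetylide by a primary homoallylic bromide in DMSO is a standard route to terminal alkynes.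

Step 16
Reactants: 23 6-methylhept-5-en-1-yne; 21 dienyl iodide
Product: 26 tris-TES tetraenyl ethyl ester, via alkenylalane 24 (not isolated), via alkenylzinc chloride 25 (not isolated)
Conditions: 23, AlMe3, Cp2ZrCl2 (cat.), CH2Cl2, rt; volatiles removed in vacuo; THF, ZnCl2, then 21, Pd(PPh3)4 (5 mol %), rt
Reagents that add atoms: trimethylaluminium, C[Al](C)C
Why: Cp2ZrCl2-catalysed syn methylalumination of the terminal alkyne of 23 places CH3 on C7' and aluminium on C6' on the same side, so that 24 forms as the E-alkenylalane while the trisubstituted C10'=C11' olefin is left alone. After surplus AlMe3 is stripped off, ZnCl2 takes over the alkenyl group with retention (25), zerovalent palladium inserts into the C5'–I bond of 21 with retention, and transmetalation followed by reductive elimination from divalent palladium forges C5'–C6'. The closest known reaction type is the one-flask zirconium-catalysed carboalumination/palladium-catalysed Negishi alkenyl–alkenyl coupling used for isoprenoid dienes and trienes. No ring is closed and no sp3 stereocentre is made; the stereochemical content is the triene geometry, with C6'=C7' fixed by the syn addition and C2'=C3' and C4'=C5' carried over because every elementary step at sp2 carbon is stereoretentive. The step needs chemoselectivity for the vinylic C–I bond, which is secured by holding C7 at the ester level (an allylic acetate would ionise to a π-allyl complex and couple with 25), by masking all three carbinols as TES ethers, and by working in THF with the weakly Lewis-acidic zinc reagent, so that the trisubstituted oxirane, deactivated by three neighbouring C–O bonds, is not opened.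

Step 17
Reactants: 26 tetraenyl ester
Product: 27 C7 allylic alcohol
Conditions: i-Bu2AlH, CH2Cl2, −78 °C; aqueous sodium potassium tartrate
Reagents that add atoms: none
Why: i-Bu2AlH reduces the conjugated ester in 1,2-fashion to the allylic alcohol at a temperature at which silyl ethers, the hindered oxirane and the tetraene do not react.

Step 18
Reactants: 27 allylic alcohol
Product: 28 C7 acetate
Conditions: Ac2O, pyridine, DMAP (cat.), CH2Cl2, 0 °C
Reagents that add atoms: acetic anhydride, CC(=O)OC(C)=O
Why: Simple acylation, with no selectivity needed because C7–OH is the only free hydroxyl.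

Step 19
Reactants: 28 tris-TES acetate
Product: 29 target CNP0106887.2
Conditions: HF·pyridine, excess pyridine, THF, 0 °C to rt
Reagents that add atoms: none
Why: Fluoride-driven cleavage of the three secondary TES ethers in pyridine-buffered HF is mild enough not to ionise the trienylic C1' carbinol, open the oxirane or shift the acetate.

**Compound list**

1 | diethyl 2,5-dihydroxyterephthalate | CCOC(=O)c1cc(O)c(cc1O)C(=O)OCC | starting material
2 | diethyl 3,6-dioxocyclohexa-1,4-diene-1,4-dicarboxylate | CCOC(=O)C1=CC(=O)C(C(=O)OCC)=CC1=O | intermediate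
3 | cyclopenta-1,3-diene | C1C=CC=C1 | starting material
4 | endo Diels–Alder adduct; angular CO2Et (C1) and H (C2) exo on the norbornene, i.e. on the convex face | CCOC(=O)[C@]12C(=O)C=C(C(=O)OCC)C(=O)[C@H]1[C@H]3C=C[C@@H]2C3 | intermediate
5 | C4–C5 epoxide of 4, oxirane on the convex face | CCOC(=O)[C@]12C(=O)[C@@H]4O[C@]4(C(=O)OCC)C(=O)[C@H]1[C@H]3C=C[C@@H]2C3 | intermediate
6 | C3,C6-diol of 5, both OH on the concave face, trans to the oxirane | CCOC(=O)[C@]12[C@@H](O)[C@@H]4O[C@]4(C(=O)OCC)[C@@H](O)[C@H]1[C@H]3C=C[C@@H]2C3 | intermediate
7 | bis-TES ether of 6 | CCOC(=O)[C@]12[C@@H](O[Si](CC)(CC)CC)[C@@H]4O[C@]4(C(=O)OCC)[C@@H](O[Si](CC)(CC)CC)[C@H]1[C@H]3C=C[C@@H]2C3 | intermediate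
8 | diethyl (1S,2S,5R,6S)-2,5-bis(triethylsilyloxy)-7-oxabicyclo[4.1.0]hept-3-ene-1,4-dicarboxylate | CCOC(=O)C1=C[C@H](O[Si](CC)(CC)CC)[C@@]2(C(=O)OCC)O[C@H]2[C@@H]1O[Si](CC)(CC)CC | intermediate
9 | as 8, with CH2OH in place of the ester on oxirane carbon C4 | CCOC(=O)C1=C[C@H](O[Si](CC)(CC)CC)[C@@]2(CO)O[C@H]2[C@@H]1O[Si](CC)(CC)CC | intermediate
10 | as 8, with CHO on oxirane carbon C4 | CCOC(=O)C1=C[C@H](O[Si](CC)(CC)CC)[C@@]2(C=O)O[C@H]2[C@@H]1O[Si](CC)(CC)CC | intermediate
11 | 1,4-bis(trimethylsilyl)buta-1,3-diyne | C[Si](C)(C)C#CC#C[Si](C)(C)C | starting material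
12 | lithium 4-(trimethylsilyl)buta-1,3-diynide | [Li]C#CC#C[Si](C)(C)C | intermediate
13 | buta-1,3-diynyl(trimethyl)silane | C#CC#C[Si](C)(C)C | intermediate
14 | dimethyl[(1E)-2-methyl-4-(trimethylsilyl)but-1-en-3-ynyl]alane | C[Al](C)/C=C(C)/C#C[Si](C)(C)C | intermediate
15 | [(3E)-4-iodo-3-methylbut-3-en-1-yn-1-yl]trimethylsilane | I/C=C(C)/C#C[Si](C)(C)C | intermediate
16 | (1E)-1-iodo-2-methylbut-1-en-3-yne | I/C=C(C)/C#C | intermediate
17 | [(1E)-2-methylbut-1-en-3-ynyl]chromium dichloride | Cl[Cr](Cl)/C=C(C)/C#C | intermediate
18 | (1'S,2'E)-1'-hydroxy-3'-methylpent-2'-en-4'-ynyl group on C4; ring as in 8, C7 ethyl ester | CCOC(=O)C1=C[C@H](O[Si](CC)(CC)CC)[C@@]2([C@@H](O)/C=C(C)/C#C)O[C@H]2[C@@H]1O[Si](CC)(CC)CC | intermediate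
19 | C1' TES ether of 18 | CCOC(=O)C1=C[C@H](O[Si](CC)(CC)CC)[C@@]2([C@@H](O[Si](CC)(CC)CC)/C=C(C)/C#C)O[C@H]2[C@@H]1O[Si](CC)(CC)CC | intermediate
20 | (2'E,4'E)-dienyl zirconocene chloride from 19 | CCOC(=O)C1=C[C@H](O[Si](CC)(CC)CC)[C@@]2([C@@H](O[Si](CC)(CC)CC)/C=C(C)/C=C/[Zr](Cl)(C3C=CC=C3)C4C=CC=C4)O[C@H]2[C@@H]1O[Si](CC)(CC)CC | intermediate
21 | (1'S,2'E,4'E)-5'-iodo-3'-methyl-1'-(triethylsilyloxy)penta-2',4'-dienyl group on C4; ring as in 8 | CCOC(=O)C1=C[C@H](O[Si](CC)(CC)CC)[C@@]2([C@@H](O[Si](CC)(CC)CC)/C=C(C)/C=C/I)O[C@H]2[C@@H]1O[Si](CC)(CC)CC | intermediate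
22 | 5-bromo-2-methylpent-2-ene | CC(C)=CCCBr | starting material
23 | 6-methylhept-5-en-1-yne | C#CCCC=C(C)C | intermediate
24 | [(1E)-2,6-dimethylhepta-1,5-dienyl]dimethylalane | C[Al](C)/C=C(\C)CCC=C(C)C | intermediate
25 | [(1E)-2,6-dimethylhepta-1,5-dienyl]zinc chloride | Cl[Zn]/C=C(\C)CCC=C(C)C | intermediate
26 | tris-TES ether, C7 ethyl ester, complete (1'S,2'E,4'E,6'E)-chain | CCOC(=O)C1=C[C@H](O[Si](CC)(CC)CC)[C@@]2([C@@H](O[Si](CC)(CC)CC)/C=C(C)/C=C/C=C(\C)CCC=C(C)C)O[C@H]2[C@@H]1O[Si](CC)(CC)CC | intermediate
27 | as 26, with CH2OH at C7 | OCC1=C[C@H](O[Si](CC)(CC)CC)[C@@]2([C@@H](O[Si](CC)(CC)CC)/C=C(C)/C=C/C=C(\C)CCC=C(C)C)O[C@H]2[C@@H]1O[Si](CC)(CC)CC | intermediate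
28 | as 26, with CH2OAc at C7 | CC(=O)OCC1=C[C@H](O[Si](CC)(CC)CC)[C@@]2([C@@H](O[Si](CC)(CC)CC)/C=C(C)/C=C/C=C(\C)CCC=C(C)C)O[C@H]2[C@@H]1O[Si](CC)(CC)CC | intermediate
29 | [(1R,2S,5R,6S)-2,5-dihydroxy-1-[(1S,2E,4E,6E)-1-hydroxy-3,7,11-trimethyldodeca-2,4,6,10-tetraenyl]-7-oxabicyclo[4.1.0]hept-3-en-4-yl]methyl acetate | CC(=O)OCC1=C[C@H](O)[C@@]2([C@@H](O)/C=C(C)/C=C/C=C(\C)CCC=C(C)C)O[C@H]2[C@@H]1O | target

**Step count**

Total step count: 19. Longest linear sequence: 15 (steps 1–8, 12–14, 16–19).

**Steps most likely to fail**

Step 2. The uncatalysed cycloaddition of this very electron-poor quinone may outrun the chiral complex, so that facial discrimination is lost.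
- The fallback moves the asymmetric event from the cycloaddition to the epoxidation and sets out from 2.
- 2 is epoxidised on one of its enantiotopic faces (its two ester-bearing double bonds are homotopic) under chiral phase-transfer catalysis. The conditions are an N-(9-anthracenylmethyl)cinchonidinium salt, t-BuOOH, solid K2CO3 and toluene at low temperature. This gives the epoxyquinone diester F1.
- 3 then adds without catalyst to the remaining ester-bearing double bond, endo and on the face away from the oxirane. The sequence comes back to the route at 5.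

Step 6. Cycloreversion may need a temperature at which loss of silyl groups or opening of the oxirane sets in, because the released dienophile is activated by one ester only.
- The fallback uses a more labile temporary ring and sets out from 2.
- 2 is combined with commercial 6,6-dimethylfulvene in place of 3 under the conditions of step 2. Fulvene adducts revert far more easily because the cross-conjugated fulvene is regained.
- The fulvene adduct F2 is taken through the operations of steps 3 to 5, namely its convex-face epoxide F3, the concave-face diol F4 and the bis-TES ether F5.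
- Heating the last of these in refluxing xylene brings the sequence back to the route at 8.

Step 12. Facial selectivity at the aldehyde may be poor, since the silyloxy group on C3 crowds the side that the Cornforth model prefers.
- In the fallback C1' is set by reagent-controlled reduction instead of by addition. It sets out from 18, used as whatever C1' epimer mixture step 12 delivers.
- Oxidation with Dess–Martin periodinane gives the cross-conjugated dienynone F6.
- Corey–Bakshi–Shibata reduction follows, with the (R)-methyl oxazaborolidine and catecholborane at −78 °C. The quaternary oxirane carbon acts as the large substituent and the alkenyl group as the small one. This comes back to the route at 18 with (S)-C1'.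

**Further compounds**

F1 | step 2 | diethyl 2,5-dioxo-7-oxabicyclo[4.1.0]hept-3-ene-1,4-dicarboxylate, oxirane configuration as in 5 | CCOC(=O)C1=CC(=O)[C@@]2(C(=O)OCC)O[C@H]2C1=O
F2 | step 6 | endo adduct of 2 and 6,6-dimethylfulvene (isopropylidene on the one-carbon bridge) | CCOC(=O)[C@]12C(=O)C=C(C(=O)OCC)C(=O)[C@H]1[C@H]3C=C[C@@H]2C3=C(C)C
F3 | step 6 | convex-face C4–C5 epoxide of F2 | CCOC(=O)[C@]12C(=O)[C@@H]4O[C@]4(C(=O)OCC)C(=O)[C@H]1[C@H]3C=C[C@@H]2C3=C(C)C
F4 | step 6 | C3,C6-diol of F3, both OH on the concave face | CCOC(=O)[C@]12[C@@H](O)[C@@H]4O[C@]4(C(=O)OCC)[C@@H](O)[C@H]1[C@H]3C=C[C@@H]2C3=C(C)C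
F5 | step 6 | bis-TES ether of F4 | CCOC(=O)[C@]12[C@@H](O[Si](CC)(CC)CC)[C@@H]4O[C@]4(C(=O)OCC)[C@@H](O[Si](CC)(CC)CC)[C@H]1[C@H]3C=C[C@@H]2C3=C(C)C
F6 | step 12 | C1' ketone of 18, (2'E)-3'-methylpent-2'-en-4'-ynoyl group on C4 | CCOC(=O)C1=C[C@H](O[Si](CC)(CC)CC)[C@@]2(C(=O)/C=C(C)/C#C)O[C@H]2[C@@H]1O[Si](CC)(CC)CC
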